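**Retrosynthetic overview**
- The C5 chlorine is installed last by electrophilic chlorination; the pyran ring comes from a desilylative 6-endo oxa-Michael closure of a primary alcohol onto a C4a-alkynyl cyclohexenone.
- That ynenone comes from Sonogashira coupling of a 3-chlorocyclohexenone with a side-chain enyne.
- The cyclohexenone (with C7 Me/OH) comes from an α-ketol ring expansion of a 1-acetylcyclopent-2-en-1-ol. This in turn derives from (S)-4-silyloxycyclopentenone by chlorination, Luche reduction, [2,3]-Wittig–Still shift (cis CH2O), allylic oxidation and acetyl-anion addition.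
- The side chain comes from an (E)-vinyl iodide made from a propargylic alcohol; its oxolane ring arises by Shi epoxidation/5-exo opening of an (E)-enyne alcohol from (S)-α-methyl-γ-butyrolactone.
- Ring order: oxolane (side chain), then five-membered carbocycle (bought), then six-membered carbocycle (ring expansion), then pyran.

Assumption: (S)-4-(tert-butyldimethylsilyloxy)cyclopent-2-enone and (S)-α-methyl-γ-butyrolactone are bought as single enantiomers; a one-flask sequence counts as one step. TBS = tert-butyldimethylsilyl, TBSO = its ether.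

**Step 1**
Reactants: 1 (S)-4-(TBSO)cyclopent-2-en-1-one
Product: 2 (S)-2-chloro-4-(TBSO)cyclopent-2-en-1-one
Conditions: PhICl2, pyridine, CH2Cl2, 0 °C → rt
Reagents that add atoms: iodobenzene dichloride, ClI(Cl)c1ccccc1
Why: α-Chlorination of the enone by chlorine addition and pyridine-induced dehydrochlorination (as for the known 2-bromo and 2-iodo analogues) installs the vinyl chloride that later serves as the coupling handle at C4a, leaving the C4 stereocentre untouched.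

**Step 2**
Reactants: 2 (S)-2-chloro-4-(TBSO)cyclopent-2-en-1-one
Product: 3 (1R,4S)-2-chloro-4-(TBSO)cyclopent-2-en-1-ol
Conditions: NaBH4, CeCl3·7H2O, MeOH, −78 °C
Reagents that add atoms: none
Why: Luche 1,2-reduction in which hydride enters anti to the 4-OTBS group, giving the cis-1,4 alcohol (1R).

**Step 3**
Reactants: 3 (1R,4S)-2-chloro-4-(TBSO)cyclopent-2-en-1-ol
Product: 4 tributyl({[(1R,4S)-2-chloro-4-(TBSO)cyclopent-2-en-1-yl]oxy}methyl)stannane
Conditions: KH, 18-crown-6 (cat.), Bu3SnCH2I, THF, 0 °C → rt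
Reagents that add atoms: tributyl(iodomethyl)stannane, CCCC[Sn](CCCC)(CCCC)CI
Why: Williamson O-alkylation of the potassium alkoxide with Still's iodomethylstannane, with no change at the stereocentres.

**Step 4**
Reactants: 4 tributyl({[(1R,4S)-2-chloro-4-(TBSO)cyclopent-2-en-1-yl]oxy}methyl)stannane
Product: 7 [(1S,5S)-2-chloro-5-(TBSO)cyclopent-2-en-1-yl]methyl TBS ether, via lithiomethyl ether 5 (not isolated), via rearranged lithium alkoxide 6 (not isolated)
Conditions: n-BuLi, THF, −78 °C; then TBSOTf, −78 → 0 °C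
Reagents that add atoms: tert-butyldimethylsilyl trifluoromethanesulfonate, CC(C)(C)[Si](C)(C)OS(=O)(=O)C(F)(F)F
Why: Tin–lithium exchange and [2,3]-Wittig–Still rearrangement deliver the CH2O unit suprafacially to the allyl terminus on the face that carried the ether oxygen, i.e. cis to OTBS (sets C8a), while the double bond moves next to the chlorine; the alkoxide is silylated in the same flask.

**Step 5**
Reactants: 7 [(1S,5S)-2-chloro-5-(TBSO)cyclopent-2-en-1-yl]methyl TBS ether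
Product: 8 (4S,5R)-3-chloro-5-(TBSO)-4-(TBSOCH2)cyclopent-2-en-1-one
Conditions: CrO3 (10 mol %), t-BuOOH (70% aq.), CH2Cl2, rt
Reagents that add atoms: tert-butyl hydroperoxide, CC(C)(C)OO
Why: Chromium-catalysed allylic C–H oxidation of the CH2 next to the vinylic CH, the regiochemistry of the classical conversion of 1-chlorocycloalkenes into 3-chlorocycloalk-2-enones; the hindered tertiary C–H beside C–Cl is left and no stereocentre is touched.

**Step 6**
Reactants: 8 (4S,5R)-3-chloro-5-(TBSO)-4-(TBSOCH2)cyclopent-2-en-1-one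
Product: 10 1-[(1S,4S,5R)-3-chloro-1-hydroxy-5-(TBSO)-4-(TBSOCH2)cyclopent-2-en-1-yl]ethan-1-one, via ethoxyvinyl carbinol lithium alkoxide 9 (not isolated)
Conditions: ethyl vinyl ether, t-BuLi, THF, −78 → 0 °C; 8, −78 °C; then 0.5 M HCl, THF, 0 °C
Reagents that add atoms: ethyl vinyl ether, C=COCC; water, O
Why: 1,2-Addition of 1-ethoxyvinyllithium (acetyl anion equivalent) to the enone carbonyl from the face anti to the adjacent OTBS and the CH2OTBS group sets the carbinol (1S) with OH cis to both, and mild acid hydrolyses the enol ether to the methyl ketone.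

**Step 7**
Reactants: 10 1-[(1S,4S,5R)-3-chloro-1-hydroxy-5-(TBSO)-4-(TBSOCH2)cyclopent-2-en-1-yl]ethan-1-one
Product: 11 (4S,5R,6R)-3-chloro-6-hydroxy-6-methyl-5-(TBSO)-4-(TBSOCH2)cyclohex-2-en-1-one
Conditions: Sc(OTf)3 (10 mol %), 4 Å MS, toluene, 50 °C
Reagents that add atoms: none
Why: Proposed new method: a chelation-controlled α-ketol (acyloin) ring expansion of a 1-acetylcyclopent-2-en-1-ol, a substrate class on which this 1,2-shift has not been shown; trivalent scandium binds the tertiary OH and the acetyl C=O as a five-membered chelate, the C1–C5 ring bond (the silyloxy-bearing sp3 carbon, favoured over the electron-poor chlorovinyl carbon by α-oxygen assistance and by the enone conjugation that develops) migrates to the activated acyl carbon, and the chelate geometry keeps the new tertiary OH on the face of the old one, cis to OTBS (6R); the closest known reactions are the Lewis-acid D-homoannulation of 17α-hydroxy-20-ketosteroids and α-ketol ring expansions of 1-acylcycloalkanols.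

**Step 8**
Reactants: 12 (S)-3-methyloxolan-2-one
Product: 13 (3S)-3-methyloxolan-2-ol (anomer mixture)
Conditions: DIBAL-H, CH2Cl2, −78 °C
Reagents that add atoms: none
Why: DIBAL half-reduction of the lactone to the lactol at low temperature, with the methyl stereocentre untouched.

**Step 9**
Reactants: 13 (3S)-3-methyloxolan-2-ol
Product: 14 (2E,4S)-6-hydroxy-2,4-dimethylhex-2-enal
Conditions: Ph3P=C(CH3)CHO, toluene, 90 °C
Reagents that add atoms: 2-(triphenylphosphoranylidene)propanal, CC(C=O)=P(c1ccccc1)(c1ccccc1)c1ccccc1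
Why: Wittig olefination of the open hydroxy-aldehyde form of the lactol with the stabilised formyl ylide is E-selective and neutral enough to keep the α-stereocentre.

**Step 10**
Reactants: 14 (2E,4S)-6-hydroxy-2,4-dimethylhex-2-enal
Product: 15 (3S,4E)-3,5-dimethylhept-4-en-6-yn-1-ol
Conditions: dimethyl (1-diazo-2-oxopropyl)phosphonate, K2CO3, MeOH, 0 °C → rt
Reagents that add atoms: dimethyl (1-diazo-2-oxopropyl)phosphonate, COP(=O)(OC)C(=[N+]=[N-])C(C)=O
Why: Ohira–Bestmann (Seyferth–Gilbert) homologation converts the enal into the terminal enyne with retention of the alkene geometry.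

**Step 11**
Reactants: 15 (3S,4E)-3,5-dimethylhept-4-en-6-yn-1-ol
Product: 17 (2R)-2-[(2S,3S)-3-methyloxolan-2-yl]but-3-yn-2-ol, via epoxy alcohol 16 (not isolated)
Conditions: D-fructose-derived Shi ketone (30 mol %), Oxone, K2CO3, Bu4NHSO4, MeCN/CH2(OMe)2/aq. buffer, 0 °C; then CSA (cat.), CH2Cl2, rt
Reagents that add atoms: potassium peroxymonosulfate (Oxone), [K+].[O-]S(=O)(=O)OO
Why: Shi asymmetric epoxidation of the trisubstituted (E)-enyne gives the (2R,3R)-epoxide under reagent control, and acid-catalysed 5-exo opening by the primary OH with inversion at the secondary epoxide carbon closes the 2,3-trans oxolane (2S) while the tertiary propargylic carbinol (R) keeps the epoxide oxygen.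

**Step 12**
Reactants: 17 (2R)-2-[(2S,3S)-3-methyloxolan-2-yl]but-3-yn-2-ol
Product: 19 (2R,3E)-4-iodo-2-[(2S,3S)-3-methyloxolan-2-yl]but-3-en-2-ol, via vinylstannane 18 (not isolated)
Conditions: Bu3SnH, PdCl2(PPh3)2 (2 mol %), THF, 0 °C; then I2, CH2Cl2, 0 °C
Reagents that add atoms: iodine, II
Why: Palladium-catalysed syn-hydrostannation places tin on the terminal carbon (the bulky tertiary carbinol blocks the internal position) and iododestannylation with retention gives the (E)-vinyl iodide.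

**Step 13**
Reactants: 19 (2R,3E)-4-iodo-2-[(2S,3S)-3-methyloxolan-2-yl]but-3-en-2-ol
Product: 20 (2R,3E)-2-[(2S,3S)-3-methyloxolan-2-yl]hex-3-en-5-yn-2-ol
Conditions: HC≡CMgBr, ZnBr2, THF, 0 °C; then 19, Pd(PPh3)4 (5 mol %), rt
Reagents that add atoms: ethynylmagnesium bromide, C#C[Mg]Br
Why: Negishi coupling of the vinyl iodide with ethynylzinc bromide gives the terminal enyne directly with retention of the E geometry.

**Step 14**
Reactants: 11 (4S,5R,6R)-3-chloro-6-hydroxy-6-methyl-5-(TBSO)-4-(TBSOCH2)cyclohex-2-en-1-one; 20 (2R,3E)-2-[(2S,3S)-3-methyloxolan-2-yl]hex-3-en-5-yn-2-ol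
Product: 21 (4S,5R,6R)-6-hydroxy-3-{(3E,5R)-5-hydroxy-5-[(2S,3S)-3-methyloxolan-2-yl]hex-3-en-1-yn-1-yl}-6-methyl-5-(TBSO)-4-(TBSOCH2)cyclohex-2-en-1-one
Conditions: Pd(PPh3)4 (5 mol %), CuI (10 mol %), i-Pr2NH, THF, 50 °C (degassed)
Reagents that add atoms: none
Why: Sonogashira coupling at the activated C–Cl bond of the β-chloroenone (a vinylogous acid chloride) joins the two fragments without touching any stereocentre.

**Step 15**
Reactants: 21 (4S,5R,6R)-6-hydroxy-3-{(3E,5R)-5-hydroxy-5-[(2S,3S)-3-methyloxolan-2-yl]hex-3-en-1-yn-1-yl}-6-methyl-5-(TBSO)-4-(TBSOCH2)cyclohex-2-en-1-one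
Product: 23 (7R,8R,8aS)-7,8-dihydroxy-3-{(1E,3R)-3-hydroxy-3-[(2S,3S)-3-methyloxolan-2-yl]but-1-en-1-yl}-7-methyl-1,7,8,8a-tetrahydro-6H-isochromen-6-one, via desilylated triol 22 (not isolated)
Conditions: TBAF, THF, 0 °C → rt; AcOH quench
Reagents that add atoms: none
Why: Fluoride removes both TBS groups and the freed primary alkoxide adds to the alkyne terminus of the ynenone in a 6-endo-dig 1,6-oxa-Michael addition (the δ-carbon is the electrophilic site, and attack by the secondary oxygen would need a bridged ring), closing the pyran as the conjugated dienol ether.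

**Step 16**
Reactants: 23 (7R,8R,8aS)-7,8-dihydroxy-3-{(1E,3R)-3-hydroxy-3-[(2S,3S)-3-methyloxolan-2-yl]but-1-en-1-yl}-7-methyl-1,7,8,8a-tetrahydro-6H-isochromen-6-one
Product: 24 (7R,8R,8aS)-5-chloro-7,8-dihydroxy-3-{(1E,3R)-3-hydroxy-3-[(2S,3S)-3-methyloxolan-2-yl]but-1-en-1-yl}-7-methyl-1,7,8,8a-tetrahydro-6H-isochromen-6-one
Conditions: NCS, CH2Cl2, 0 °C
Reagents that add atoms: N-chlorosuccinimide, O=C1CCC(=O)N1Cl
Why: Electrophilic chlorination at C5, the α-carbon of the δ-alkoxy dienone and the position halogenated in azaphilone-type vinylogous esters, gives the target.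

**Compound list**
1 | (S)-4-(TBSO)cyclopent-2-en-1-one | O=C1C=C[C@@H](O[Si](C)(C)C(C)(C)C)C1 | starting material
2 | (S)-2-chloro-4-(TBSO)cyclopent-2-en-1-one | O=C1C(Cl)=C[C@@H](O[Si](C)(C)C(C)(C)C)C1 | intermediate
3 | (1R,4S)-2-chloro-4-(TBSO)cyclopent-2-en-1-ol | O[C@H]1C(Cl)=C[C@@H](O[Si](C)(C)C(C)(C)C)C1 | intermediate
4 | tributyl({[(1R,4S)-2-chloro-4-(TBSO)cyclopent-2-en-1-yl]oxy}methyl)stannane | CCCC[Sn](CCCC)(CCCC)CO[C@H]1C(Cl)=C[C@@H](O[Si](C)(C)C(C)(C)C)C1 | intermediate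
5 | {[(1R,4S)-2-chloro-4-(TBSO)cyclopent-2-en-1-yl]oxy}methyllithium | [Li]CO[C@H]1C(Cl)=C[C@@H](O[Si](C)(C)C(C)(C)C)C1 | intermediate
6 | lithium [(1S,5S)-2-chloro-5-(TBSO)cyclopent-2-en-1-yl]methanolate | [Li]OC[C@@H]1C(Cl)=CC[C@@H]1O[Si](C)(C)C(C)(C)C | intermediate
7 | [(1S,5S)-2-chloro-5-(TBSO)cyclopent-2-en-1-yl]methyl TBS ether | CC(C)(C)[Si](C)(C)OC[C@@H]1C(Cl)=CC[C@@H]1O[Si](C)(C)C(C)(C)C | intermediate
8 | (4S,5R)-3-chloro-5-(TBSO)-4-(TBSOCH2)cyclopent-2-en-1-one | O=C1C=C(Cl)[C@@H](CO[Si](C)(C)C(C)(C)C)[C@H]1O[Si](C)(C)C(C)(C)C | intermediate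
9 | lithium (1S,4S,5R)-3-chloro-1-(1-ethoxyethenyl)-5-(TBSO)-4-(TBSOCH2)cyclopent-2-en-1-olate | C=C(OCC)[C@]1(O[Li])C=C(Cl)[C@@H](CO[Si](C)(C)C(C)(C)C)[C@H]1O[Si](C)(C)C(C)(C)C | intermediate
10 | 1-[(1S,4S,5R)-3-chloro-1-hydroxy-5-(TBSO)-4-(TBSOCH2)cyclopent-2-en-1-yl]ethan-1-one | CC(=O)[C@]1(O)C=C(Cl)[C@@H](CO[Si](C)(C)C(C)(C)C)[C@H]1O[Si](C)(C)C(C)(C)C | intermediate
11 | (4S,5R,6R)-3-chloro-6-hydroxy-6-methyl-5-(TBSO)-4-(TBSOCH2)cyclohex-2-en-1-one | O=C1C=C(Cl)[C@@H](CO[Si](C)(C)C(C)(C)C)[C@@H](O[Si](C)(C)C(C)(C)C)[C@@]1(C)O | intermediate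
12 | (S)-3-methyloxolan-2-one | C[C@H]1CCOC1=O | starting material
13 | (3S)-3-methyloxolan-2-ol | C[C@H]1CCOC1O | intermediate
14 | (2E,4S)-6-hydroxy-2,4-dimethylhex-2-enal | O=C/C(C)=C/[C@@H](C)CCO | intermediate
15 | (3S,4E)-3,5-dimethylhept-4-en-6-yn-1-ol | C#C/C(C)=C/[C@@H](C)CCO | intermediate
16 | (3S)-3-[(2R,3R)-3-ethynyl-3-methyloxiran-2-yl]butan-1-ol | C#C[C@@]1(C)O[C@@H]1[C@@H](C)CCO | intermediate
17 | (2R)-2-[(2S,3S)-3-methyloxolan-2-yl]but-3-yn-2-ol | C[C@H]1CCO[C@@H]1[C@](C)(O)C#C | intermediate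
18 | (2R,3E)-2-[(2S,3S)-3-methyloxolan-2-yl]-4-(tributylstannyl)but-3-en-2-ol | C[C@H]1CCO[C@@H]1[C@](C)(O)/C=C/[Sn](CCCC)(CCCC)CCCC | intermediate
19 | (2R,3E)-4-iodo-2-[(2S,3S)-3-methyloxolan-2-yl]but-3-en-2-ol | C[C@H]1CCO[C@@H]1[C@](C)(O)/C=C/I | intermediate
20 | (2R,3E)-2-[(2S,3S)-3-methyloxolan-2-yl]hex-3-en-5-yn-2-ol | C[C@H]1CCO[C@@H]1[C@](C)(O)/C=C/C#C | intermediate
21 | (4S,5R,6R)-6-hydroxy-3-{(3E,5R)-5-hydroxy-5-[(2S,3S)-3-methyloxolan-2-yl]hex-3-en-1-yn-1-yl}-6-methyl-5-(TBSO)-4-(TBSOCH2)cyclohex-2-en-1-one | O=C1C=C(C#C/C=C/[C@@](C)(O)[C@H]2OCC[C@@H]2C)[C@@H](CO[Si](C)(C)C(C)(C)C)[C@@H](O[Si](C)(C)C(C)(C)C)[C@@]1(C)O | intermediate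
22 | (4S,5R,6R)-5,6-dihydroxy-4-(hydroxymethyl)-3-{(3E,5R)-5-hydroxy-5-[(2S,3S)-3-methyloxolan-2-yl]hex-3-en-1-yn-1-yl}-6-methylcyclohex-2-en-1-one | O=C1C=C(C#C/C=C/[C@@](C)(O)[C@H]2OCC[C@@H]2C)[C@@H](CO)[C@@H](O)[C@@]1(C)O | intermediate
23 | (7R,8R,8aS)-7,8-dihydroxy-3-{(1E,3R)-3-hydroxy-3-[(2S,3S)-3-methyloxolan-2-yl]but-1-en-1-yl}-7-methyl-1,7,8,8a-tetrahydro-6H-isochromen-6-one | C[C@H]1CCO[C@@H]1[C@](C)(O)/C=C/C1=CC2=CC(=O)[C@](C)(O)[C@H](O)[C@@H]2CO1 | intermediate
24 | (7R,8R,8aS)-5-chloro-7,8-dihydroxy-3-{(1E,3R)-3-hydroxy-3-[(2S,3S)-3-methyloxolan-2-yl]but-1-en-1-yl}-7-methyl-1,7,8,8a-tetrahydro-6H-isochromen-6-one | C[C@H]1CCO[C@@H]1[C@](C)(O)/C=C/C1=CC2=C(Cl)C(=O)[C@](C)(O)[C@H](O)[C@@H]2CO1 | target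

**Step count and risk**
Total: 16 steps. Longest linear sequence: 10 steps (steps 1–7, then 14–16); the side-chain branch is 6 steps (8–13) before the union.

Most likely to fail, first: step 7 (the proposed ring expansion). The chlorovinyl ring carbon may migrate instead of the silyloxy-bearing carbon, which would erode the C7 configuration, and the Lewis acid may ionise or desilylate the substrate. The fallback uses known chemistry, sets out from 8 and comes back at 11. Ring homologation of enone 8 with trimethylsilyldiazomethane and AlMe3 (diazoalkane insertion on the saturated α-carbon side of an enone), followed by acidic work-up, gives (4S,5S)-3-chloro-5-(TBSO)-4-(TBSOCH2)cyclohex-2-en-1-one F4. Enolate hydroxylation (LiHMDS, Davis oxaziridine) and TMSCl give the α-silyloxy ketone (4S,5R)-3-chloro-5-(TBSO)-4-(TBSOCH2)-6-(trimethylsilyloxy)cyclohex-2-en-1-one F5. Its enolate (LiHMDS) is methylated with MeI on the face anti to the neighbouring OTBS to give (4S,5R,6R)-3-chloro-6-methyl-5-(TBSO)-4-(TBSOCH2)-6-(trimethylsilyloxy)cyclohex-2-en-1-one F6. Citric acid in MeOH then frees the tertiary alcohol 11.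

Second: step 4 (Wittig–Still shift on a cyclopentenyl 2-chloroallyl ether). A [1,2]-shift or simple protonation of the lithiomethyl ether may compete. The fallback sets out from 3 and comes back at 7. PhNCO converts 3 into (1R,4S)-2-chloro-4-(TBSO)cyclopent-2-en-1-yl N-phenylcarbamate F1. Deprotonation (MeLi) and the organocopper reagent from (isopropoxydimethylsilyl)methylmagnesium chloride and CuI give carbamate-directed syn-SN2' substitution to {[(1R,5S)-2-chloro-5-(TBSO)cyclopent-2-en-1-yl]methyl}(isopropoxy)dimethylsilane F2. Tamao oxidation (H2O2, KF, KHCO3) gives [(1S,5S)-2-chloro-5-(TBSO)cyclopent-2-en-1-yl]methanol F3, and TBSCl/imidazole gives 7.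

Third: step 16 (last-step chlorination). C4 or the side-chain diene may compete with C5, and over-chlorination is possible. The fallback sets out from 11 and comes back at 24 by placing the chlorine before the pyran is made. PhICl2/pyridine α-chlorinates 11 to (4S,5R,6R)-2,3-dichloro-6-hydroxy-6-methyl-5-(TBSO)-4-(TBSOCH2)cyclohex-2-en-1-one F7. Sonogashira coupling with 20, selective for the β-chlorine, gives (4S,5R,6R)-2-chloro-6-hydroxy-3-{(3E,5R)-5-hydroxy-5-[(2S,3S)-3-methyloxolan-2-yl]hex-3-en-1-yn-1-yl}-6-methyl-5-(TBSO)-4-(TBSOCH2)cyclohex-2-en-1-one F8. TBAF desilylation with 6-endo closure then gives 24 directly.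

**Further compounds**
F1 | step 4 | (1R,4S)-2-chloro-4-(TBSO)cyclopent-2-en-1-yl N-phenylcarbamate | O=C(Nc1ccccc1)O[C@H]1C(Cl)=C[C@@H](O[Si](C)(C)C(C)(C)C)C1
F2 | step 4 | {[(1R,5S)-2-chloro-5-(TBSO)cyclopent-2-en-1-yl]methyl}(isopropoxy)dimethylsilane | CC(C)O[Si](C)(C)C[C@@H]1C(Cl)=CC[C@@H]1O[Si](C)(C)C(C)(C)C
F3 | step 4 | [(1S,5S)-2-chloro-5-(TBSO)cyclopent-2-en-1-yl]methanol | OC[C@@H]1C(Cl)=CC[C@@H]1O[Si](C)(C)C(C)(C)C
F4 | step 7 | (4S,5S)-3-chloro-5-(TBSO)-4-(TBSOCH2)cyclohex-2-en-1-one | O=C1C=C(Cl)[C@@H](CO[Si](C)(C)C(C)(C)C)[C@@H](O[Si](C)(C)C(C)(C)C)C1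
F5 | step 7 | (4S,5R)-3-chloro-5-(TBSO)-4-(TBSOCH2)-6-(trimethylsilyloxy)cyclohex-2-en-1-one (C6 epimers) | O=C1C=C(Cl)[C@@H](CO[Si](C)(C)C(C)(C)C)[C@@H](O[Si](C)(C)C(C)(C)C)C1O[Si](C)(C)C
F6 | step 7 | (4S,5R,6R)-3-chloro-6-methyl-5-(TBSO)-4-(TBSOCH2)-6-(trimethylsilyloxy)cyclohex-2-en-1-one | O=C1C=C(Cl)[C@@H](CO[Si](C)(C)C(C)(C)C)[C@@H](O[Si](C)(C)C(C)(C)C)[C@@]1(C)O[Si](C)(C)C
F7 | step 16 | (4S,5R,6R)-2,3-dichloro-6-hydroxy-6-methyl-5-(TBSO)-4-(TBSOCH2)cyclohex-2-en-1-one | O=C1C(Cl)=C(Cl)[C@@H](CO[Si](C)(C)C(C)(C)C)[C@@H](O[Si](C)(C)C(C)(C)C)[C@@]1(C)O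
F8 | step 16 | (4S,5R,6R)-2-chloro-6-hydroxy-3-{(3E,5R)-5-hydroxy-5-[(2S,3S)-3-methyloxolan-2-yl]hex-3-en-1-yn-1-yl}-6-methyl-5-(TBSO)-4-(TBSOCH2)cyclohex-2-en-1-one | O=C1C(Cl)=C(C#C/C=C/[C@@](C)(O)[C@H]2OCC[C@@H]2C)[C@@H](CO[Si](C)(C)C(C)(C)C)[C@@H](O[Si](C)(C)C(C)(C)C)[C@@]1(C)O
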